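**Retrosynthetic overview**

1. 16 ⇐ 15: the last step frees 3-OH, 2'-OH and 5'-OH (benzyl ethers) and 5-OH (the methyl ether peri to C4=O) with BCl3.
2. 15 ⇐ 13: ring C is closed by the C4–C4a bond. Ring A carries oxygen on C5, C6, C7, C8 and C8a, so C4a is its only C–H and lies ortho to O1; a carboxyl carbon tethered through O1–C2=C3 can acylate nowhere else.
3. 13 ⇐ 12 ⇐ 11 + 4: O1–C2 by addition–elimination of the tetramethoxyphenoxide on an enol triflate; 11 ⇐ 10 ⇐ 9 + 8: C2–C3 by acylation of an ester enolate.
4. 8 ⇐ 5 (benzylation, saponification, acid chloride); 4 ⇐ 1 (formylation, Baeyer–Villiger oxidation).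
5. Ring order: rings A and B come from 1 and 5; ring C is the only ring formed, in step 10.

Key step: step 10

Remark: the target has no stereocentre. The only stereo-element in the route is the alkene geometry of 11–14; the isomer with the ester or acid carbonyl cis to the β-oxygen substituent is (E), because the benzyloxy oxygen outranks the carboxyl carbon at C2 of the propenoate. Compounds 1, 5 and 9 are taken as commercial.

**Route**

Step 1
Reactants: 1 1,2,3,4-tetramethoxybenzene
Product: 2 2,3,4,5-tetramethoxybenzaldehyde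
Conditions: POCl3, DMF, 0 → 80 °C; then aq. NaOAc
Reagents that add atoms: N,N-dimethylformamide, CN(C)C=O; water, O
Why: Vilsmeier–Haack formylation: the two free positions of 1 are equivalent and each is ortho and para to a methoxy group, so the chloroiminium ion should give a single aldehyde after hydrolysis.

Step 2
Reactants: 2 2,3,4,5-tetramethoxybenzaldehyde
Product: 4 2,3,4,5-tetramethoxyphenol, via aryl formate 3 (not isolated)
Conditions: mCPBA, CH2Cl2, 0 °C → rt; aq. NaHCO3 wash; then Et3N (cat.), MeOH, rt
Reagents that add atoms: 3-chloroperoxybenzoic acid (mCPBA), OOC(=O)c1cccc(Cl)c1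
Why: Baeyer–Villiger (Dakin-type) oxidation: in the Criegee adduct the electron-rich aryl group migrates in preference to hydrogen, and methanol transesterifies the aryl formate to the free phenol.

Step 3
Reactants: 5 2,5-dihydroxybenzoic acid
Product: 6 benzyl 2,5-bis(benzyloxy)benzoate
Conditions: BnBr (3.5 equiv), K2CO3, DMF, 60 °C
Reagents that add atoms: benzyl bromide, BrCc1ccccc1
Why: Williamson O-alkylation: carbonate deprotonates the acid and both phenols and the three oxygen nucleophiles are benzylated by SN2 displacement, the hydrogen-bonded 2-OH reacting last on warming.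

Step 4
Reactants: 6 benzyl 2,5-bis(benzyloxy)benzoate
Product: 7 2,5-bis(benzyloxy)benzoic acid
Conditions: KOH, THF/MeOH/H2O, 65 °C; then aq. HCl
Reagents that add atoms: potassium hydroxide, [K+].[OH-]
Why: Ester saponification (BAc2): hydroxide cleaves only the benzyl ester, the aryl benzyl ethers being inert to base.

Step 5
Reactants: 7 2,5-bis(benzyloxy)benzoic acid
Product: 8 2,5-bis(benzyloxy)benzoyl chloride
Conditions: (COCl)2, DMF (cat.), CH2Cl2, 0 °C → rt; concentrate, use crude
Reagents that add atoms: oxalyl chloride, O=C(Cl)C(Cl)=O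
Why: Acid chloride formation through the chloroiminium species from oxalyl chloride and catalytic DMF, under conditions that leave aryl benzyl ethers untouched.

Step 6
Reactants: 9 methyl benzyloxyacetate; 8 2,5-bis(benzyloxy)benzoyl chloride
Product: 10 methyl 2-(benzyloxy)-3-[2,5-bis(benzyloxy)phenyl]-3-oxopropanoate (racemic)
Conditions: 9 (2.2 equiv), LiN(SiMe3)2 (2.2 equiv), THF, −78 °C; then 8, −78 → −40 °C; aq. NH4Cl
Reagents that add atoms: none
Why: Crossed Claisen-type C-acylation of a lithium ester enolate by an acid chloride: the glycolate enolate is formed irreversibly at −78 °C, the non-enolisable aroyl chloride is the only electrophile, and the second equivalent of enolate deprotonates the more acidic product and so stops over-acylation.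

Step 7
Reactants: 10 methyl 2-(benzyloxy)-3-[2,5-bis(benzyloxy)phenyl]-3-oxopropanoate
Product: 11 methyl (2E)-2-(benzyloxy)-3-[2,5-bis(benzyloxy)phenyl]-3-{[(trifluoromethyl)sulfonyl]oxy}prop-2-enoate (TfO cis to CO2Me)
Conditions: NaH, Et2O, 0 °C; then Tf2O, −20 → 0 °C
Reagents that add atoms: trifluoromethanesulfonic anhydride, O=S(=O)(OS(=O)(=O)C(F)(F)F)C(F)(F)F
Why: O-sulfonylation of a β-keto ester enolate: the sodium-chelated enolate holds the enolate oxygen syn to the ester carbonyl and is triflated on oxygen, which should favour the (E)-enol triflate.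

Step 8
Reactants: 11 methyl (2E)-2-(benzyloxy)-3-[2,5-bis(benzyloxy)phenyl]-3-{[(trifluoromethyl)sulfonyl]oxy}prop-2-enoate; 4 2,3,4,5-tetramethoxyphenol
Product: 12 methyl (2E)-2-(benzyloxy)-3-[2,5-bis(benzyloxy)phenyl]-3-(2,3,4,5-tetramethoxyphenoxy)prop-2-enoate (ArO cis to CO2Me)
Conditions: Cs2CO3, DMF, 0 °C → rt
Reagents that add atoms: none
Why: Nucleophilic vinylic substitution by addition–elimination: the caesium phenoxide adds to the β-carbon, which is activated by the ester and the triflyloxy group, and the ester enolate expels triflate, expected mainly with retention of geometry.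

Step 9
Reactants: 12 methyl (2E)-2-(benzyloxy)-3-[2,5-bis(benzyloxy)phenyl]-3-(2,3,4,5-tetramethoxyphenoxy)prop-2-enoate
Product: 13 (2E)-2-(benzyloxy)-3-[2,5-bis(benzyloxy)phenyl]-3-(2,3,4,5-tetramethoxyphenoxy)prop-2-enoic acid (CO2H cis to ArO)
Conditions: LiOH·H2O, THF/MeOH/H2O, rt → 40 °C; then cold dilute HCl to pH 3–4
Reagents that add atoms: lithium hydroxide, [Li+].[OH-]
Why: Ester saponification: hydroxide attacks the methyl ester carbonyl while the aryl enol ether and benzyl ethers are stable to base, and mild cold acidification avoids hydrolysis of the enol ether.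

Step 10
Reactants: 13 (2E)-2-(benzyloxy)-3-[2,5-bis(benzyloxy)phenyl]-3-(2,3,4,5-tetramethoxyphenoxy)prop-2-enoic acid
Product: 15 3-(benzyloxy)-2-[2,5-bis(benzyloxy)phenyl]-5,6,7,8-tetramethoxy-4H-chromen-4-one, via mixed trifluoroacetic anhydride 14 (not isolated)
Conditions: (CF3CO)2O (1.5 equiv), CH2Cl2, 0 °C → rt
Reagents that add atoms: none
Why: Trifluoroacetic anhydride turns the acid into the mixed anhydride 14, whose acyl carbon (future C4, free or as an incipient acylium ion) is held over C4a by the O1–C2=C3 tether because the carboxyl group is cis to the aryloxy group; C4a attacks it, and loss of trifluoroacetate and of the C4a proton gives the pyranone. This is an intramolecular Friedel–Crafts acylation of the Ruhemann/Simonis kind, by which β-aryloxyacrylic and β-aryloxycinnamic acids are closed to chromones. Ring C closes in a six-membered mode, 6-exo-trig at the acyl C=O, with the C4a–C8a bond of ring A inside the new ring. No stereocentre is formed. Regioselectivity needs no control because C4a is the only C–H of ring A, activated by O1 and the C5 methoxy group (ortho) and the C7 methoxy group (para); closure onto C6' of ring B to an indenone is disfavoured by the (E) geometry, the strained five-membered ring and the lower nucleophilicity of ring B, and any (Z)-acid can cross over by reversible protonation at C3 of the push–pull alkene. The oxygen-rich ring should make a Lewis acid unnecessary, so the three benzyl ethers should survive.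

Step 11
Reactants: 15 3-(benzyloxy)-2-[2,5-bis(benzyloxy)phenyl]-5,6,7,8-tetramethoxy-4H-chromen-4-one
Product: 16 2-(2,5-dihydroxyphenyl)-3,5-dihydroxy-6,7,8-trimethoxy-4H-chromen-4-one
Conditions: BCl3 (1 M in CH2Cl2, excess), C6HMe5 (pentamethylbenzene, excess), CH2Cl2, −78 → 0 °C; then MeOH, dilute aq. HCl, under argon
Reagents that add atoms: none
Why: Lewis-acid ether cleavage with cation scavenging: BCl3 ionises the three O-benzyl bonds at low temperature while pentamethylbenzene captures the benzyl cations, and on warming the boron chelated between the C4 carbonyl and the peri C5 oxygen delivers chloride to that methyl group only, the 6-, 7- and 8-methoxy groups having no such chelate.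

**Compound list**

1 | 1,2,3,4-tetramethoxybenzene | COc1ccc(OC)c(OC)c1OC | starting material
2 | 2,3,4,5-tetramethoxybenzaldehyde | COc1cc(C=O)c(OC)c(OC)c1OC | intermediate
3 | 2,3,4,5-tetramethoxyphenyl formate | COc1cc(OC=O)c(OC)c(OC)c1OC | intermediate (not isolated)
4 | 2,3,4,5-tetramethoxyphenol | COc1cc(O)c(OC)c(OC)c1OC | intermediate
5 | 2,5-dihydroxybenzoic acid | OC(=O)c1cc(O)ccc1O | starting material
6 | benzyl 2,5-bis(benzyloxy)benzoate | O=C(OCc1ccccc1)c1cc(OCc2ccccc2)ccc1OCc1ccccc1 | intermediate
7 | 2,5-bis(benzyloxy)benzoic acid | OC(=O)c1cc(OCc2ccccc2)ccc1OCc1ccccc1 | intermediate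
8 | 2,5-bis(benzyloxy)benzoyl chloride | ClC(=O)c1cc(OCc2ccccc2)ccc1OCc1ccccc1 | intermediate
9 | methyl benzyloxyacetate | COC(=O)COCc1ccccc1 | starting material
10 | methyl 2-(benzyloxy)-3-[2,5-bis(benzyloxy)phenyl]-3-oxopropanoate (racemic) | COC(=O)C(OCc1ccccc1)C(=O)c1cc(OCc2ccccc2)ccc1OCc1ccccc1 | intermediate
11 | methyl (2E)-2-(benzyloxy)-3-[2,5-bis(benzyloxy)phenyl]-3-{[(trifluoromethyl)sulfonyl]oxy}prop-2-enoate | COC(=O)/C(OCc1ccccc1)=C(\OS(=O)(=O)C(F)(F)F)c1cc(OCc2ccccc2)ccc1OCc1ccccc1 | intermediate
12 | methyl (2E)-2-(benzyloxy)-3-[2,5-bis(benzyloxy)phenyl]-3-(2,3,4,5-tetramethoxyphenoxy)prop-2-enoate | COC(=O)/C(OCc1ccccc1)=C(\Oc1cc(OC)c(OC)c(OC)c1OC)c1cc(OCc2ccccc2)ccc1OCc1ccccc1 | intermediate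
13 | (2E)-2-(benzyloxy)-3-[2,5-bis(benzyloxy)phenyl]-3-(2,3,4,5-tetramethoxyphenoxy)prop-2-enoic acid | OC(=O)/C(OCc1ccccc1)=C(\Oc1cc(OC)c(OC)c(OC)c1OC)c1cc(OCc2ccccc2)ccc1OCc1ccccc1 | intermediate
14 | (2E)-2-(benzyloxy)-3-[2,5-bis(benzyloxy)phenyl]-3-(2,3,4,5-tetramethoxyphenoxy)prop-2-enoic trifluoroacetic anhydride | FC(F)(F)C(=O)OC(=O)/C(OCc1ccccc1)=C(\Oc1cc(OC)c(OC)c(OC)c1OC)c1cc(OCc2ccccc2)ccc1OCc1ccccc1 | intermediate (not isolated)
15 | 3-(benzyloxy)-2-[2,5-bis(benzyloxy)phenyl]-5,6,7,8-tetramethoxy-4H-chromen-4-one | COc1c(OC)c(OC)c2c(=O)c(OCc3ccccc3)c(-c3cc(OCc4ccccc4)ccc3OCc3ccccc3)oc2c1OC | intermediate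
16 | 2-(2,5-dihydroxyphenyl)-3,5-dihydroxy-6,7,8-trimethoxy-4H-chromen-4-one | COc1c(OC)c(O)c2c(=O)c(O)c(-c3cc(O)ccc3O)oc2c1OC | target

**Step count**

Total step count: 11. Longest linear sequence: 9 steps (5 → 16, steps 3–11).

**Steps most likely to fail**

Step 8. The phenoxide may add too slowly to the tetrasubstituted β-carbon, which carries a donor oxygen on its neighbour and an ortho-substituted aryl group. It may instead attack the sulfur of the triflate, transferring the triflyl group and returning the enolate of 10. The fallback sets out from 11 and 4 and makes the same C–O bond by cross-coupling instead of addition–elimination: Pd2(dba)3 as source of zerovalent palladium, 2-di-tert-butylphosphino-2',4',6'-triisopropylbiphenyl, K3PO4, toluene, 80 °C. Oxidative addition into the C–OTf bond, exchange of triflate for phenoxide and C–O reductive elimination should give the aryl enol ether with retention of geometry. The path comes back to the route at 12 and makes no compound outside the list (F0).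

Step 10. The mixed anhydride may be too weak an electrophile, since its acyl carbon is the acceptor end of a vinylogous carbonate. The reagent may also trifluoroacetylate C4a, or the alkene may drift to the isomer that closes onto ring B. The fallback sets out from 4 and 8 and closes ring C at O1–C2 by the Baker–Venkataraman sequence. Phenol 4 is C-acetylated at its only free position (AcOH, BF3·OEt2, 80 °C, O-acylation then Fries shift) to give 1-(2-hydroxy-3,4,5,6-tetramethoxyphenyl)ethan-1-one F1. Esterification with 8 (pyridine, DMAP, CH2Cl2) gives 2-acetyl-3,4,5,6-tetramethoxyphenyl 2,5-bis(benzyloxy)benzoate F2. Base-induced acyl transfer (KOH, pyridine, 50 °C) gives 1-[2,5-bis(benzyloxy)phenyl]-3-(2-hydroxy-3,4,5,6-tetramethoxyphenyl)propane-1,3-dione F3. Cyclodehydration (p-TsOH, toluene, reflux) gives 2-[2,5-bis(benzyloxy)phenyl]-5,6,7,8-tetramethoxy-4H-chromen-4-one F4. Epoxidation of the C2=C3 bond with dimethyldioxirane (acetone/CH2Cl2, 0 °C) and acid-catalysed opening (p-TsOH, cat.) gives 2-[2,5-bis(benzyloxy)phenyl]-3-hydroxy-5,6,7,8-tetramethoxy-4H-chromen-4-one F5. F5 differs from 15 only in the free 3-OH, so it is taken through the conditions of step 11 and comes back to the route at 16.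

Step 11. Benzyl cations may C-alkylate the electron-rich rings, demethylation may run on from C5 to C6 through the 5-O-boron chelate, or cleavage of the 5-methyl ether may stay incomplete; the hydroquinone ring of the product may also be oxidised on work-up. The fallback sets out from 15 and separates the two events. Hydrogenolysis (H2, palladium on carbon (Pd/C), EtOAc/MeOH, rt) gives 2-(2,5-dihydroxyphenyl)-3-hydroxy-5,6,7,8-tetramethoxy-4H-chromen-4-one F6. Chelation-controlled demethylation of the peri methyl ether with AlCl3 in MeCN (rt → 50 °C, then dilute HCl, under argon) then gives 16, where the path comes back to the route.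

**Further compounds**

F0 | step 8 | none | none
F1 | step 10 | 1-(2-hydroxy-3,4,5,6-tetramethoxyphenyl)ethan-1-one | CC(=O)c1c(O)c(OC)c(OC)c(OC)c1OC
F2 | step 10 | 2-acetyl-3,4,5,6-tetramethoxyphenyl 2,5-bis(benzyloxy)benzoate | CC(=O)c1c(OC(=O)c2cc(OCc3ccccc3)ccc2OCc2ccccc2)c(OC)c(OC)c(OC)c1OC
F3 | step 10 | 1-[2,5-bis(benzyloxy)phenyl]-3-(2-hydroxy-3,4,5,6-tetramethoxyphenyl)propane-1,3-dione | O=C(CC(=O)c1c(O)c(OC)c(OC)c(OC)c1OC)c1cc(OCc2ccccc2)ccc1OCc1ccccc1
F4 | step 10 | 2-[2,5-bis(benzyloxy)phenyl]-5,6,7,8-tetramethoxy-4H-chromen-4-one | COc1c(OC)c(OC)c2c(=O)cc(-c3cc(OCc4ccccc4)ccc3OCc3ccccc3)oc2c1OC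
F5 | step 10 | 2-[2,5-bis(benzyloxy)phenyl]-3-hydroxy-5,6,7,8-tetramethoxy-4H-chromen-4-one | COc1c(OC)c(OC)c2c(=O)c(O)c(-c3cc(OCc4ccccc4)ccc3OCc3ccccc3)oc2c1OC
F6 | step 11 | 2-(2,5-dihydroxyphenyl)-3-hydroxy-5,6,7,8-tetramethoxy-4H-chromen-4-one | COc1c(OC)c(OC)c2c(=O)c(O)c(-c3cc(O)ccc3O)oc2c1OC
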